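**Retrosynthetic overview**
- Target ⇐ removal of two aryl silyl ethers ⇐ late linear prenylation of an aryl bromide (the prenyl alkene would not survive the alkene cleavage, so it enters afterwards).
- Free acid ⇐ oxidative cleavage of a vinyl group; methyl ester ⇐ an aldehyde (oxidation, then methylation). The two carboxyls differ by origin, so no regioselective esterification is needed.
- Key step: the central C–C bond and both stereocentres come from one stereodivergent dual iridium/amine α-allylation of a 3-arylpropanal with a racemic aryl vinyl carbinol. This replaces the usual auxiliary enolate alkylation or Stobbe/hydrogenation route.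
- The aldehyde comes from a chemoselective Heck reaction of a bromo-iodo-phenol silyl ether with allyl alcohol; the carbinol from a vinyl Grignard addition.
- No ring is formed; both benzene rings are bought intact.

Assumption: in step 4 the (S)-amine fixes the benzyl-bearing carbon and the (S)-ligand fixes the aryl-bearing carbon as drawn; the amine sense follows the usual face-shielding model, the ligand sense is taken from recollection, and because the two catalysts act independently only the ligand enantiomer would be exchanged if its sense proved opposite.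

**Step 1**
Reactants: 1 2-bromo-5-iodophenol
Product: 2 (2-bromo-5-iodophenoxy)tri(propan-2-yl)silane
Conditions: TIPSCl, imidazole, DMF, 23 °C
Reagents that add atoms: chlorotri(propan-2-yl)silane (TIPSCl), CC(C)[Si](Cl)(C(C)C)C(C)C
Why: Imidazole-promoted O-silylation of the phenol gives a bulky TIPS ether that should survive the Heck, oxidation and aqueous-base coupling steps; no stereocentre is involved.

**Step 2**
Reactants: 2 (2-bromo-5-iodophenoxy)tri(propan-2-yl)silane; 3 prop-2-en-1-ol (allyl alcohol)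
Product: 5 3-[4-bromo-3-(triisopropylsilyloxy)phenyl]propanal, via enol 4 (not isolated)
Conditions: Pd(OAc)2 (3 mol %), Bu4NCl, NaHCO3, DMF, 40 °C
Reagents that add atoms: none
Why: Jeffery-type Mizoroki–Heck arylation of allyl alcohol, in which zerovalent palladium inserts into C–I far faster than into C–Br and β-hydride elimination towards the carbinol gives enol 4, which tautomerises to the aldehyde.

**Step 3**
Reactants: 6 4-(tert-butyldimethylsilyloxy)benzaldehyde
Product: 8 racemic 1-[4-(tert-butyldimethylsilyloxy)phenyl]prop-2-en-1-ol, via magnesium alkoxide 7 (not isolated)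
Conditions: CH2=CHMgBr, THF, −78 to 0 °C; aq NH4Cl
Reagents that add atoms: vinylmagnesium bromide, C=C[Mg]Br
Why: Grignard 1,2-addition to the aldehyde; the racemate suffices because step 4 ionises the carbinol and is enantioconvergent.

**Step 4**
Reactants: 5 3-[4-bromo-3-(triisopropylsilyloxy)phenyl]propanal (2 equiv); 8 racemic 1-[4-(tert-butyldimethylsilyloxy)phenyl]prop-2-en-1-ol
Product: 9 (2R,3R)-2-[[4-bromo-3-(triisopropylsilyloxy)phenyl]methyl]-3-[4-(tert-butyldimethylsilyloxy)phenyl]pent-4-enal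
Conditions: [Ir(cod)Cl]2 (3 mol %), (S)-BINOL-derived N-dibenzo[b,f]azepinyl phosphoramidite (P,olefin ligand, 12 mol %), (S)-2-[bis(3,5-bis(trifluoromethyl)phenyl)(trimethylsilyloxy)methyl]pyrrolidine (10 mol %), (MeO)2P(O)OH (promoter), ClCH2CH2Cl, 25 °C
Reagents that add atoms: none
Why: Stereodivergent dual iridium/enamine catalysis (Krautwald–Carreira α-allylation of linear aldehydes): 8 is ionised to a chiral trivalent iridium π-allyl complex that the chiral enamine of 5 attacks at the aryl-bearing terminus, so the ligand sets the aryl-bearing centre (R) and the face-shielding amine sets the benzyl-bearing centre (R), each under independent catalyst control.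

**Step 5**
Reactants: 9 (2R,3R)-2-[[4-bromo-3-(triisopropylsilyloxy)phenyl]methyl]-3-[4-(tert-butyldimethylsilyloxy)phenyl]pent-4-enal
Product: 10 (2R,3R)-2-[[4-bromo-3-(triisopropylsilyloxy)phenyl]methyl]-3-[4-(tert-butyldimethylsilyloxy)phenyl]pent-4-enoic acid
Conditions: NaClO2, NaH2PO4, 2-methyl-2-butene, t-BuOH/H2O, 0 °C
Reagents that add atoms: sodium chlorite, [Na+].[O-]Cl=O
Why: Pinnick (Lindgren–Kraus) oxidation at about pH 4 converts the aldehyde to the acid without enolising the α-centre, and the alkene scavenger keeps HOCl away from the vinyl group and the silyloxyarenes.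

**Step 6**
Reactants: 10 (2R,3R)-2-[[4-bromo-3-(triisopropylsilyloxy)phenyl]methyl]-3-[4-(tert-butyldimethylsilyloxy)phenyl]pent-4-enoic acid
Product: 11 methyl (2R,3R)-2-[[4-bromo-3-(triisopropylsilyloxy)phenyl]methyl]-3-[4-(tert-butyldimethylsilyloxy)phenyl]pent-4-enoate
Conditions: Me3SiCHN2, PhMe/MeOH, 0 °C
Reagents that add atoms: (trimethylsilyl)diazomethane, C[Si](C)(C)C=[N+]=[N-]
Why: Base-free diazoalkane esterification fixes this carboxyl as the methyl ester of the target with no chance of epimerisation.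

**Step 7**
Reactants: 11 methyl (2R,3R)-2-[[4-bromo-3-(triisopropylsilyloxy)phenyl]methyl]-3-[4-(tert-butyldimethylsilyloxy)phenyl]pent-4-enoate
Product: 14 (2R,3R)-3-[[4-bromo-3-(triisopropylsilyloxy)phenyl]methyl]-2-[4-(tert-butyldimethylsilyloxy)phenyl]-4-methoxy-4-oxobutanoic acid, via ozonide 12 (not isolated), via aldehyde 13 (not isolated)
Conditions: O3, CH2Cl2, −78 °C; PPh3, −78 to 23 °C; then NaClO2, NaH2PO4, 2-methyl-2-butene, t-BuOH/H2O, 0 °C
Reagents that add atoms: ozone, [O-][O+]=O; sodium chlorite, [Na+].[O-]Cl=O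
Why: Ozonolysis of the only alkene with reductive work-up gives α-aryl aldehyde 13, which is oxidised at once under buffered Pinnick conditions, the same sequence that turns 3-arylalkenes into 2-arylalkanoic acids without racemisation; neither stereocentre is touched.

**Step 8**
Reactants: 14 (2R,3R)-3-[[4-bromo-3-(triisopropylsilyloxy)phenyl]methyl]-2-[4-(tert-butyldimethylsilyloxy)phenyl]-4-methoxy-4-oxobutanoic acid; 15 4,4,5,5-tetramethyl-2-(3-methylbut-2-enyl)-1,3,2-dioxaborolane (prenylboronic acid pinacol ester)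
Product: 16 (2R,3R)-2-[4-(tert-butyldimethylsilyloxy)phenyl]-4-methoxy-3-[[4-(3-methylbut-2-enyl)-3-(triisopropylsilyloxy)phenyl]methyl]-4-oxobutanoic acid
Conditions: Pd(OAc)2 (5 mol %), tBuXPhos (10 mol %), K3PO4, THF/H2O, 40 °C; then aq NaH2PO4
Reagents that add atoms: none
Why: Suzuki–Miyaura allyl–aryl coupling in which the hindered di-tert-butylbiarylphosphine steers the allylpalladium to the isomer with palladium on the primary carbon, so reductive elimination gives the linear prenyl arene; the carboxylate is not enolisable and phosphate cannot deprotonate the ester α-carbon, so both centres hold.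

**Step 9**
Reactants: 16 (2R,3R)-2-[4-(tert-butyldimethylsilyloxy)phenyl]-4-methoxy-3-[[4-(3-methylbut-2-enyl)-3-(triisopropylsilyloxy)phenyl]methyl]-4-oxobutanoic acid
Product: 17 (2R,3R)-2-(4-hydroxyphenyl)-3-[[3-hydroxy-4-(3-methylbut-2-enyl)phenyl]methyl]-4-methoxy-4-oxobutanoic acid (CNP0437978.2)
Conditions: Bu4NF/AcOH (1:1), THF, 0 °C
Reagents that add atoms: none
Why: Fluoride-induced desilylation of both aryl silyl ethers, buffered with acetic acid to avoid ester hydrolysis, epimerisation at the α-aryl carbon and acid-promoted cyclisation of the ortho-prenylphenol to a chroman.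

**Compound list**
1 | 2-bromo-5-iodophenol | Oc1cc(I)ccc1Br | starting material
2 | (2-bromo-5-iodophenoxy)tri(propan-2-yl)silane | CC(C)[Si](Oc1cc(I)ccc1Br)(C(C)C)C(C)C | intermediate
3 | prop-2-en-1-ol | C=CCO | starting material
4 | 3-[4-bromo-3-(triisopropylsilyloxy)phenyl]prop-1-en-1-ol (enol) | OC=CCc1ccc(Br)c(O[Si](C(C)C)(C(C)C)C(C)C)c1 | intermediate
5 | 3-[4-bromo-3-(triisopropylsilyloxy)phenyl]propanal | O=CCCc1ccc(Br)c(O[Si](C(C)C)(C(C)C)C(C)C)c1 | intermediate
6 | 4-(tert-butyldimethylsilyloxy)benzaldehyde | CC(C)(C)[Si](C)(C)Oc1ccc(C=O)cc1 | starting material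
7 | bromomagnesium 1-[4-(tert-butyldimethylsilyloxy)phenyl]prop-2-en-1-olate (racemic) | C=CC(O[Mg]Br)c1ccc(O[Si](C)(C)C(C)(C)C)cc1 | intermediate
8 | racemic 1-[4-(tert-butyldimethylsilyloxy)phenyl]prop-2-en-1-ol | C=CC(O)c1ccc(O[Si](C)(C)C(C)(C)C)cc1 | intermediate
9 | (2R,3R)-2-[[4-bromo-3-(triisopropylsilyloxy)phenyl]methyl]-3-[4-(tert-butyldimethylsilyloxy)phenyl]pent-4-enal | O=C[C@H](Cc1ccc(Br)c(O[Si](C(C)C)(C(C)C)C(C)C)c1)[C@@H](C=C)c1ccc(O[Si](C)(C)C(C)(C)C)cc1 | intermediate
10 | (2R,3R)-2-[[4-bromo-3-(triisopropylsilyloxy)phenyl]methyl]-3-[4-(tert-butyldimethylsilyloxy)phenyl]pent-4-enoic acid | OC(=O)[C@H](Cc1ccc(Br)c(O[Si](C(C)C)(C(C)C)C(C)C)c1)[C@@H](C=C)c1ccc(O[Si](C)(C)C(C)(C)C)cc1 | intermediate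
11 | methyl (2R,3R)-2-[[4-bromo-3-(triisopropylsilyloxy)phenyl]methyl]-3-[4-(tert-butyldimethylsilyloxy)phenyl]pent-4-enoate | COC(=O)[C@H](Cc1ccc(Br)c(O[Si](C(C)C)(C(C)C)C(C)C)c1)[C@@H](C=C)c1ccc(O[Si](C)(C)C(C)(C)C)cc1 | intermediate
12 | methyl (2R,3R)-2-[[4-bromo-3-(triisopropylsilyloxy)phenyl]methyl]-3-[4-(tert-butyldimethylsilyloxy)phenyl]-3-(1,2,4-trioxolan-3-yl)propanoate (ozonide, mixed at the trioxolane carbon) | COC(=O)[C@H](Cc1ccc(Br)c(O[Si](C(C)C)(C(C)C)C(C)C)c1)[C@@H](C1OCOO1)c1ccc(O[Si](C)(C)C(C)(C)C)cc1 | intermediate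
13 | methyl (2R,3R)-2-[[4-bromo-3-(triisopropylsilyloxy)phenyl]methyl]-3-[4-(tert-butyldimethylsilyloxy)phenyl]-4-oxobutanoate | COC(=O)[C@H](Cc1ccc(Br)c(O[Si](C(C)C)(C(C)C)C(C)C)c1)[C@@H](C=O)c1ccc(O[Si](C)(C)C(C)(C)C)cc1 | intermediate
14 | (2R,3R)-3-[[4-bromo-3-(triisopropylsilyloxy)phenyl]methyl]-2-[4-(tert-butyldimethylsilyloxy)phenyl]-4-methoxy-4-oxobutanoic acid | COC(=O)[C@H](Cc1ccc(Br)c(O[Si](C(C)C)(C(C)C)C(C)C)c1)[C@@H](C(=O)O)c1ccc(O[Si](C)(C)C(C)(C)C)cc1 | intermediate
15 | 4,4,5,5-tetramethyl-2-(3-methylbut-2-enyl)-1,3,2-dioxaborolane | CC(C)=CCB1OC(C)(C)C(C)(C)O1 | starting material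
16 | (2R,3R)-2-[4-(tert-butyldimethylsilyloxy)phenyl]-4-methoxy-3-[[4-(3-methylbut-2-enyl)-3-(triisopropylsilyloxy)phenyl]methyl]-4-oxobutanoic acid | COC(=O)[C@H](Cc1ccc(CC=C(C)C)c(O[Si](C(C)C)(C(C)C)C(C)C)c1)[C@@H](C(=O)O)c1ccc(O[Si](C)(C)C(C)(C)C)cc1 | intermediate
17 | (2R,3R)-2-(4-hydroxyphenyl)-3-[[3-hydroxy-4-(3-methylbut-2-enyl)phenyl]methyl]-4-methoxy-4-oxobutanoic acid | COC(=O)[C@H](Cc1ccc(CC=C(C)C)c(O)c1)[C@@H](C(=O)O)c1ccc(O)cc1 | target

**Totals**
Total step count: 9. Longest linear sequence: 8 steps (steps 1, 2, 4, 5, 6, 7, 8, 9); step 3 is the one-step side branch.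

**Three steps most likely to fail**

Step 4 (dual catalysis). The risks are loss of diastereomer ratio through epimerisation of aldehyde 9, a slow reaction with these silyloxy substrates, or the ligand sense noted in the assumption. The fallback is a substrate-controlled Ireland–Claisen rearrangement with 1,3-chirality transfer; it sets out from 5 and 6 and comes back to the route at 13. Chlorite oxidation of 5 gives 3-[4-bromo-3-(triisopropylsilyloxy)phenyl]propanoic acid F1. Wittig reaction of 6 with Ph3P=CHC(O)CH3 gives (E)-4-[4-(tert-butyldimethylsilyloxy)phenyl]but-3-en-2-one F2. Reduction of F2 with BH3·SMe2 and the (R)-methyl oxazaborolidine (CBS) catalyst gives (2S,3E)-4-[4-(tert-butyldimethylsilyloxy)phenyl]but-3-en-2-ol F3. DCC/DMAP coupling of F1 with F3 gives (2S,3E)-4-[4-(tert-butyldimethylsilyloxy)phenyl]but-3-en-2-yl 3-[4-bromo-3-(triisopropylsilyloxy)phenyl]propanoate F4. LiN(iPr)2 in THF at −78 °C followed by Me3SiCl gives the (E)-trimethylsilyl ketene acetal F5, which is not isolated. On warming it rearranges through a chair transition state (methyl and aryl equatorial, benzyl axial) to the trimethylsilyl ester F6, also not isolated. Work-up hydrolyses this to (2R,3R,4E)-2-[[4-bromo-3-(triisopropylsilyloxy)phenyl]methyl]-3-[4-(tert-butyldimethylsilyloxy)phenyl]hex-4-enoic acid F7. Me3SiCHN2 gives its methyl ester F8, ozone gives the methyl-substituted ozonide F9, and PPh3 releases aldehyde 13, which is oxidised to 14 as in step 7.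

Step 8 (linear prenylation of a hindered, electron-rich aryl bromide). The risks are branched 1,1-dimethylallyl product or sluggish oxidative addition next to the silyloxy group. The fallback reverses the polarity of the coupling; it sets out from 14 and comes back at 16. Miyaura borylation (B2pin2, KOAc, Pd(dppf)Cl2, dioxane, 80 °C) gives (2R,3R)-2-[4-(tert-butyldimethylsilyloxy)phenyl]-4-methoxy-4-oxo-3-[[4-(4,4,5,5-tetramethyl-1,3,2-dioxaborolan-2-yl)-3-(triisopropylsilyloxy)phenyl]methyl]butanoic acid F11. Coupling of F11 with 1-bromo-3-methylbut-2-ene (Pd(PPh3)4, K2CO3, THF/H2O) then delivers the aryl group to the unsubstituted terminus of the π-prenyl palladium intermediate and gives 16.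

Step 7 (ozonolysis and oxidation). The risks are ozone attack on the silyloxyarenes and epimerisation of α-aryl aldehyde 13. The fallback replaces ozonide chemistry by osmium dihydroxylation with periodate glycol cleavage; it sets out from 11 and comes back at 13. OsO4 (cat.), NaIO4 and 2,6-lutidine in dioxane/H2O convert 11 into methyl (2R,3R)-2-[[4-bromo-3-(triisopropylsilyloxy)phenyl]methyl]-3-[4-(tert-butyldimethylsilyloxy)phenyl]-4,5-dihydroxypentanoate F10. F10 is not isolated, so it cannot lactonise onto the ester, and is cleaved as it forms to 13, which is then oxidised with chlorite to 14.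

**Further compounds**
F1 | step 4 | 3-[4-bromo-3-(triisopropylsilyloxy)phenyl]propanoic acid | OC(=O)CCc1ccc(Br)c(O[Si](C(C)C)(C(C)C)C(C)C)c1
F2 | step 4 | (E)-4-[4-(tert-butyldimethylsilyloxy)phenyl]but-3-en-2-one | CC(=O)/C=C/c1ccc(O[Si](C)(C)C(C)(C)C)cc1
F3 | step 4 | (2S,3E)-4-[4-(tert-butyldimethylsilyloxy)phenyl]but-3-en-2-ol | C[C@H](O)/C=C/c1ccc(O[Si](C)(C)C(C)(C)C)cc1
F4 | step 4 | (2S,3E)-4-[4-(tert-butyldimethylsilyloxy)phenyl]but-3-en-2-yl 3-[4-bromo-3-(triisopropylsilyloxy)phenyl]propanoate | C[C@H](OC(=O)CCc1ccc(Br)c(O[Si](C(C)C)(C(C)C)C(C)C)c1)/C=C/c1ccc(O[Si](C)(C)C(C)(C)C)cc1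
F5 | step 4 | (E)-trimethylsilyl ketene acetal of F4 | C[C@H](O/C(O[Si](C)(C)C)=C\Cc1ccc(Br)c(O[Si](C(C)C)(C(C)C)C(C)C)c1)/C=C/c1ccc(O[Si](C)(C)C(C)(C)C)cc1
F6 | step 4 | trimethylsilyl (2R,3R,4E)-2-[[4-bromo-3-(triisopropylsilyloxy)phenyl]methyl]-3-[4-(tert-butyldimethylsilyloxy)phenyl]hex-4-enoate | C[Si](C)(C)OC(=O)[C@H](Cc1ccc(Br)c(O[Si](C(C)C)(C(C)C)C(C)C)c1)[C@@H](/C=C/C)c1ccc(O[Si](C)(C)C(C)(C)C)cc1
F7 | step 4 | (2R,3R,4E)-2-[[4-bromo-3-(triisopropylsilyloxy)phenyl]methyl]-3-[4-(tert-butyldimethylsilyloxy)phenyl]hex-4-enoic acid | OC(=O)[C@H](Cc1ccc(Br)c(O[Si](C(C)C)(C(C)C)C(C)C)c1)[C@@H](/C=C/C)c1ccc(O[Si](C)(C)C(C)(C)C)cc1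
F8 | step 4 | methyl (2R,3R,4E)-2-[[4-bromo-3-(triisopropylsilyloxy)phenyl]methyl]-3-[4-(tert-butyldimethylsilyloxy)phenyl]hex-4-enoate | COC(=O)[C@H](Cc1ccc(Br)c(O[Si](C(C)C)(C(C)C)C(C)C)c1)[C@@H](/C=C/C)c1ccc(O[Si](C)(C)C(C)(C)C)cc1
F9 | step 4 | methyl (2R,3R)-2-[[4-bromo-3-(triisopropylsilyloxy)phenyl]methyl]-3-[4-(tert-butyldimethylsilyloxy)phenyl]-3-(5-methyl-1,2,4-trioxolan-3-yl)propanoate | COC(=O)[C@H](Cc1ccc(Br)c(O[Si](C(C)C)(C(C)C)C(C)C)c1)[C@@H](C1OC(C)OO1)c1ccc(O[Si](C)(C)C(C)(C)C)cc1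
F10 | step 7 | methyl (2R,3R)-2-[[4-bromo-3-(triisopropylsilyloxy)phenyl]methyl]-3-[4-(tert-butyldimethylsilyloxy)phenyl]-4,5-dihydroxypentanoate | COC(=O)[C@H](Cc1ccc(Br)c(O[Si](C(C)C)(C(C)C)C(C)C)c1)[C@@H](C(O)CO)c1ccc(O[Si](C)(C)C(C)(C)C)cc1
F11 | step 8 | (2R,3R)-2-[4-(tert-butyldimethylsilyloxy)phenyl]-4-methoxy-4-oxo-3-[[4-(4,4,5,5-tetramethyl-1,3,2-dioxaborolan-2-yl)-3-(triisopropylsilyloxy)phenyl]methyl]butanoic acid | COC(=O)[C@H](Cc1ccc(B2OC(C)(C)C(C)(C)O2)c(O[Si](C(C)C)(C(C)C)C(C)C)c1)[C@@H](C(=O)O)c1ccc(O[Si](C)(C)C(C)(C)C)cc1
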